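**Retrosynthetic overview**
1. The target comes from the 15-deoxy compound by allylic CH3 to CHO oxidation, and the O9 acetate from a 9-hydroxy elemanolide.
2. Key step: an acyclic 1,6-dialdehyde is closed at C8–C9 by SmI2 pinacol coupling. The cyclohexane forms first. The O8 alkoxide then closes the γ-lactone on C12 in the same flask.
3. Both formyl groups (C8, C9) are released together by periodate cleavage of two glyceraldehyde-derived dioxolanes.
4. C6–C7 comes from an indium Barbier allylation of a C6 aldehyde with a Baylis–Hillman bromide (sets C6, C7), followed by the angelate.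
5. C5–C10 comes from an Ireland–Claisen rearrangement of a Z-allylic senecioate (sets C5, C10), itself made by Nozaki–Hiyama–Kishi coupling.

Atom labels: C1 to C15 are the elemane positions of the target. The ring is C5 to C10. C14 methyl and the C1=C2 vinyl sit on C10, C4(=C3)C15 on C5, and C11(=C13)C12 on C7. Dioxolane A sits on C9. Dioxolane B sits on C7, and its ring CH is C8.

Assumption: 5 and 14 are bought as such, and the quoted diastereomer ratios are estimates.

**Step 1**
Reactants: 1 but-2-yn-1-ol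
Product: 2 (Z)-3-iodobut-2-en-1-ol
Conditions: NaAlH2(OCH2CH2OMe)2, THF, 0 to 23 °C; then I2, −78 °C
Reagents that add atoms: iodine [I][I]
Why: Hydroxyl-directed trans-hydroalumination of the propargylic alcohol places aluminium on C3 anti to the new hydrogen, and iodinolysis with retention gives only the Z vinyl iodide.

**Step 2**
Reactants: 2 (Z)-3-iodobut-2-en-1-ol, 3 3-methylbut-2-enoyl chloride
Product: 4 (Z)-3-iodobut-2-enyl 3-methylbut-2-enoate
Conditions: pyridine, CH2Cl2, 0 °C
Reagents that add atoms: none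
Why: This is plain O-acylation of a primary alcohol, and pyridine is too weak a base to form the vinylketene, so the conjugated senecioate is kept and no stereocentre is made.

**Step 3**
Reactants: 4 (Z)-3-iodobut-2-enyl 3-methylbut-2-enoate, 5 (R)-2,2-dimethyl-1,3-dioxolane-4-carbaldehyde
Product: 6 (Z)-(4S)-4-[(4R)-2,2-dimethyl-1,3-dioxolan-4-yl]-3-methyl-4-(triethylsilyloxy)but-2-enyl 3-methylbut-2-enoate
Conditions: CrCl2 (15 mol %), NiCl2 (2 mol %), Mn, Et3SiCl, DMF–THF, 23 °C
Reagents that add atoms: chlorotriethylsilane CC[Si](Cl)(CC)CC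
Why: This Nozaki–Hiyama–Kishi coupling is catalytic in chromium (Mn reduces, Et3SiCl frees the chromium alkoxide and caps O9), the alkene geometry is retained, and Felkin–Anh attack anti to the dioxolane C–O bond gives the anti (9S) ether in about 4:1, the minor epimer being removed on silica.

**Step 4**
Reactants: 6 (Z)-(4S)-4-[(4R)-2,2-dimethyl-1,3-dioxolan-4-yl]-3-methyl-4-(triethylsilyloxy)but-2-enyl 3-methylbut-2-enoate
Product: 9 (2S,3S)-3-{(S)-[(4R)-2,2-dimethyl-1,3-dioxolan-4-yl](triethylsilyloxy)methyl}-3-methyl-2-(prop-1-en-2-yl)pent-4-enal, via silyl ketene acetal 7 (not isolated), via trimethylsilyl ester 8 (not isolated)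
Conditions: LiN(i-Pr)2, THF, −78 °C; Me3SiCl; −78 to 45 °C; then i-Bu2AlH, −78 °C; aq. potassium sodium tartrate
Reagents that add atoms: chlorotrimethylsilane C[Si](C)(C)Cl (stays only in 7 and 8)
Why: In this Ireland–Claisen rearrangement with partial reduction of the silyl ester, γ-deprotonation of the s-cis senecioate gives the dienolate with C4 cis to OSi, the chair on the Z alkene fixes the C5/C10 relation, 1,3-allylic strain keeps H9 in the alkene plane so the new bond forms anti to the bulky dioxolane A (5S,10S), and the hindered silyl aluminium acetal survives at −78 °C so reduction stops at the aldehyde.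

**Step 5**
Reactants: 5 (R)-2,2-dimethyl-1,3-dioxolane-4-carbaldehyde, 10 tert-butyl acrylate
Product: 11 tert-butyl 2-{[(4R)-2,2-dimethyl-1,3-dioxolan-4-yl](hydroxy)methyl}acrylate (both carbinol epimers)
Conditions: DABCO (0.5 equiv), 1,4-dioxane–H2O 1:1, 23 °C, 48 h
Reagents that add atoms: none
Why: This is a Morita–Baylis–Hillman reaction, and the new carbinol centre forms as a mixture that is erased in the next step while the dioxolane centre is untouched.

**Step 6**
Reactants: 11 tert-butyl 2-{[(4R)-2,2-dimethyl-1,3-dioxolan-4-yl](hydroxy)methyl}acrylate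
Product: 12 tert-butyl (Z)-2-(bromomethyl)-3-[(4S)-2,2-dimethyl-1,3-dioxolan-4-yl]acrylate
Conditions: NBS, Me2S, CH2Cl2, 0 to 23 °C
Reagents that add atoms: N-bromosuccinimide O=C1CCC(=O)N1Br
Why: Corey–Kim-type activation of the alcohol is followed by SN2′ attack of bromide, which gives the trisubstituted Z bromide (dioxolane B cis to CH2Br) usual for Baylis–Hillman adducts.

**Step 7**
Reactants: 9 (2S,3S)-3-{(S)-[(4R)-2,2-dimethyl-1,3-dioxolan-4-yl](triethylsilyloxy)methyl}-3-methyl-2-(prop-1-en-2-yl)pent-4-enal, 12 tert-butyl (Z)-2-(bromomethyl)-3-[(4S)-2,2-dimethyl-1,3-dioxolan-4-yl]acrylate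
Product: 13 tert-butyl (3S,4S,5S,6S)-3-[(4S)-2,2-dimethyl-1,3-dioxolan-4-yl]-6-{(S)-[(4R)-2,2-dimethyl-1,3-dioxolan-4-yl](triethylsilyloxy)methyl}-4-hydroxy-6-methyl-2-methylidene-5-(prop-1-en-2-yl)oct-7-enoate
Conditions: In powder, THF–H2O 1:1, 23 °C
Reagents that add atoms: none
Why: In this indium Barbier allylation (SE2′) through a closed chair, the γ-substituent cis to CH2In sits axial and gives the 6,7-syn adduct, the same axial group disfavours the Felkin rotamer by a syn-pentane clash so the anti-Felkin 6S carbinol forms, the allyl face anti to the CH2–O carbon of dioxolane B (H8 inside) gives 7S, and the tert-butyl ester does not lactonise on O6.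

**Step 8**
Reactants: 13 tert-butyl hydroxy ester from step 7, 14 (Z)-2-methylbut-2-enoic anhydride (angelic anhydride)
Product: 15 tert-butyl (3S,4S,5S,6S)-3-[(4S)-2,2-dimethyl-1,3-dioxolan-4-yl]-6-{(S)-[(4R)-2,2-dimethyl-1,3-dioxolan-4-yl](triethylsilyloxy)methyl}-6-methyl-4-[(Z)-2-methylbut-2-enoyloxy]-2-methylidene-5-(prop-1-en-2-yl)oct-7-enoate
Conditions: LiN(SiMe3)2 (1.1 equiv), THF, −40 to 0 °C
Reagents that add atoms: none
Why: The lithium alkoxide is acylated by the anhydride without a nucleophilic catalyst, so the angelate keeps its Z geometry, O6 is the only free hydroxyl, and no stereocentre is touched.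

**Step 9**
Reactants: 15 tert-butyl angelate from step 8
Product: 17 tert-butyl (3S,4S,5S,6S)-3,6-diformyl-6-methyl-4-[(Z)-2-methylbut-2-enoyloxy]-2-methylidene-5-(prop-1-en-2-yl)oct-7-enoate, via pentaol 16 (not isolated)
Conditions: AcOH–H2O 4:1, 40 °C; evaporate; NaIO4 (3.3 equiv), THF–pH 7 phosphate buffer, 0 °C; used at once
Reagents that add atoms: none
Why: Mild acid removes the silyl ether and both acetonides while the tert-butyl ester resists lactonisation, and neutral Malaprade cleavage then cuts the C9 triol twice and the C8 diol once, so both aldehydes appear at pH 7 where the labile C7–H is not epimerised or conjugated.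

**Step 10**
Reactants: 17 tert-butyl dialdehyde from step 9
Product: 19 (5S,6S,7S,8R,9S,10S)-6-angeloyloxy-9-hydroxyelema-1,3,11(13)-trien-8,12-olide, via cis-diol samarium diolate 18 (not isolated)
Conditions: SmI2 (2.5 equiv), THF, −78 °C, 1 h; then 23 °C, 3 h; aq. citric acid
Reagents that add atoms: none
Why: This intramolecular SmI2 pinacol coupling with alkoxide lactonisation proceeds through the chair that keeps isopropenyl, vinyl and the C7 side chain equatorial, where the two ketyl oxygens are bridged by one trivalent samarium and must be cis, the β,β pair would put O8 syn-axial to C14 and the angelate, so the α,α (8R,9S) diolate forms and its equatorial O8, trans to the equatorial C11 unit, attacks the tert-butyl ester to give the trans-fused α-methylene lactone while axial O9 cannot close a five-membered ring.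

**Step 11**
Reactants: 19 (5S,6S,7S,8R,9S,10S)-6-angeloyloxy-9-hydroxyelema-1,3,11(13)-trien-8,12-olide
Product: 20 (5S,6S,7S,8R,9S,10S)-9-acetoxy-6-angeloyloxyelema-1,3,11(13)-trien-8,12-olide
Conditions: Ac2O, DMAP (0.2 equiv), pyridine, CH2Cl2, 23 °C
Reagents that add atoms: acetic anhydride CC(=O)OC(C)=O
Why: DMAP-catalysed acetylation acts on the only free hydroxyl (axial, neopentyl O9) with retention at C9.

**Step 12**
Reactants: 20 (5S,6S,7S,8R,9S,10S)-9-acetoxy-6-angeloyloxyelema-1,3,11(13)-trien-8,12-olide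
Product: 21 (5R,6S,7S,8R,9S,10S)-9-acetoxy-6-angeloyloxy-15-oxoelema-1,3,11(13)-trien-8,12-olide (target)
Conditions: SeO2 (1.2 equiv), 1,4-dioxane, 80 °C
Reagents that add atoms: selenium dioxide O=[Se]=O
Why: In this Riley allylic oxidation (ene reaction, then 2,3-shift) the isopropenyl group is the only electron-rich alkene with an accessible allylic C–H, since the vinyl has none, the acrylate and angelate are electron-poor and C5–H is buried, so C15H3 becomes CHO without touching a stereocentre (the C5 descriptor changes only by priority).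

**Compound list**
1 | but-2-yn-1-ol | CC#CCO | starting material
2 | (Z)-3-iodobut-2-en-1-ol | OC/C=C(/C)I | intermediate
3 | 3-methylbut-2-enoyl chloride (senecioyl chloride) | CC(C)=CC(=O)Cl | starting material
4 | (Z)-3-iodobut-2-enyl 3-methylbut-2-enoate | CC(C)=CC(=O)OC/C=C(/C)I | intermediate
5 | (R)-2,2-dimethyl-1,3-dioxolane-4-carbaldehyde | O=C[C@H]1COC(C)(C)O1 | starting material
6 | (Z)-(4S)-4-[(4R)-2,2-dimethyl-1,3-dioxolan-4-yl]-3-methyl-4-(triethylsilyloxy)but-2-enyl 3-methylbut-2-enoate | CC(C)=CC(=O)OC/C=C(/C)[C@H](O[Si](CC)(CC)CC)[C@H]1COC(C)(C)O1 | intermediate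
7 | (1Z)-trimethylsilyl ketene acetal of 6 (C4 cis to OSiMe3) | C=C(C)/C=C(\O[Si](C)(C)C)OC/C=C(/C)[C@H](O[Si](CC)(CC)CC)[C@H]1COC(C)(C)O1 | intermediate
8 | trimethylsilyl (2S,3S)-3-{(S)-[(4R)-2,2-dimethyl-1,3-dioxolan-4-yl](triethylsilyloxy)methyl}-3-methyl-2-(prop-1-en-2-yl)pent-4-enoate | C[Si](C)(C)OC(=O)[C@@H](C(C)=C)[C@](C)(C=C)[C@H](O[Si](CC)(CC)CC)[C@H]1COC(C)(C)O1 | intermediate
9 | (2S,3S)-3-{(S)-[(4R)-2,2-dimethyl-1,3-dioxolan-4-yl](triethylsilyloxy)methyl}-3-methyl-2-(prop-1-en-2-yl)pent-4-enal | O=C[C@@H](C(C)=C)[C@](C)(C=C)[C@H](O[Si](CC)(CC)CC)[C@H]1COC(C)(C)O1 | intermediate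
10 | tert-butyl acrylate | C=CC(=O)OC(C)(C)C | starting material
11 | tert-butyl 2-{[(4R)-2,2-dimethyl-1,3-dioxolan-4-yl](hydroxy)methyl}acrylate (carbinol epimers) | CC(C)(C)OC(=O)C(=C)C(O)[C@H]1COC(C)(C)O1 | intermediate
12 | tert-butyl (Z)-2-(bromomethyl)-3-[(4S)-2,2-dimethyl-1,3-dioxolan-4-yl]acrylate | CC(C)(C)OC(=O)/C(CBr)=C/[C@H]1COC(C)(C)O1 | intermediate
13 | tert-butyl (3S,4S,5S,6S)-4-hydroxy ester carrying dioxolane B on C7 and the silyloxy dioxolane A unit on C10 (full name in step 7) | CC(C)(C)OC(=O)C(=C)[C@H]([C@H]1COC(C)(C)O1)[C@@H](O)[C@@H](C(C)=C)[C@](C)(C=C)[C@H](O[Si](CC)(CC)CC)[C@H]2COC(C)(C)O2 | intermediate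
14 | (Z)-2-methylbut-2-enoic anhydride (angelic anhydride) | C/C=C(/C)C(=O)OC(=O)/C(C)=C\C | starting material
15 | O6 angelate of 13 (full name in step 8) | CC(C)(C)OC(=O)C(=C)[C@H]([C@H]1COC(C)(C)O1)[C@@H](OC(=O)/C(C)=C\C)[C@@H](C(C)=C)[C@](C)(C=C)[C@H](O[Si](CC)(CC)CC)[C@H]2COC(C)(C)O2 | intermediate
16 | tert-butyl (3R,4S,5S,6S)-3-[(1S)-1,2-dihydroxyethyl]-6-methyl-4-[(Z)-2-methylbut-2-enoyloxy]-2-methylidene-5-(prop-1-en-2-yl)-6-[(1S,2R)-1,2,3-trihydroxypropyl]oct-7-enoate | CC(C)(C)OC(=O)C(=C)[C@H]([C@H](O)CO)[C@@H](OC(=O)/C(C)=C\C)[C@@H](C(C)=C)[C@](C)(C=C)[C@H](O)[C@H](O)CO | intermediate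
17 | tert-butyl (3S,4S,5S,6S)-3,6-diformyl-6-methyl-4-[(Z)-2-methylbut-2-enoyloxy]-2-methylidene-5-(prop-1-en-2-yl)oct-7-enoate | CC(C)(C)OC(=O)C(=C)[C@H](C=O)[C@@H](OC(=O)/C(C)=C\C)[C@@H](C(C)=C)[C@](C)(C=C)C=O | intermediate
18 | tert-butyl (5S,6S,7R,8R,9S,10S)-6-angeloyloxy-8,9-dihydroxyelema-1,3,11(13)-trien-12-oate (formed as its samarium diolate) | C=C[C@]1(C)[C@H](O)[C@H](O)[C@@H](C(=C)C(=O)OC(C)(C)C)[C@@H](OC(=O)/C(C)=C\C)[C@H]1C(C)=C | intermediate
19 | (5S,6S,7S,8R,9S,10S)-6-angeloyloxy-9-hydroxyelema-1,3,11(13)-trien-8,12-olide | C=C[C@]1(C)[C@H](O)[C@@H]2OC(=O)C(=C)[C@H]2[C@@H](OC(=O)/C(C)=C\C)[C@H]1C(C)=C | intermediate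
20 | (5S,6S,7S,8R,9S,10S)-9-acetoxy-6-angeloyloxyelema-1,3,11(13)-trien-8,12-olide | C=C[C@]1(C)[C@H](OC(C)=O)[C@@H]2OC(=O)C(=C)[C@H]2[C@@H](OC(=O)/C(C)=C\C)[C@H]1C(C)=C | intermediate
21 | (5R,6S,7S,8R,9S,10S)-9-acetoxy-6-angeloyloxy-15-oxoelema-1,3,11(13)-trien-8,12-olide | C=C[C@]1(C)[C@H](OC(C)=O)[C@@H]2OC(=O)C(=C)[C@H]2[C@@H](OC(=O)/C(C)=C\C)[C@H]1C(=C)C=O | target

**Total step count:** 12.
**Longest linear sequence:** 10 (steps 1, 2, 3, 4, 7, 8, 9, 10, 11, 12).

**Three steps most likely to fail**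

Step 10 (pinacol and lactonisation). A ketyl may add 7-endo to the acrylate, or 17 may isomerise before it couples. The fallback sets out from 17 and comes back at 18. The same C8–C9 bond is first made as an alkene by McMurry coupling with low-valent titanium (TiCl4, Zn, pyridine, THF), giving tert-butyl 6-angeloyloxyelema-1,3,8,11(13)-tetraen-12-oate F1. One equivalent of OsO4 in pyridine at −40 °C then adds to the ring cis-alkene from the α face. That face lies anti to the axial C14 methyl and the C7 side chain. The other alkenes react more slowly: the vinyl is neopentyl, the isopropenyl is flanked, and the acrylate and angelate are electron-poor. The product is 18, which closes to 19 with catalytic camphorsulfonic acid in warm toluene.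

Step 4 (Claisen and partial reduction in one flask). The bulky axial C9 group may open a boat pathway and erode the ratio, and i-Bu2AlH may over-reduce. The fallback sets out from 6 and comes back at 9, and it separates the two jobs. Only the rearrangement is run, and 8 is hydrolysed with aqueous NaHCO3 in methanol to (2S,3S)-3-{(S)-[(4R)-2,2-dimethyl-1,3-dioxolan-4-yl](triethylsilyloxy)methyl}-3-methyl-2-(prop-1-en-2-yl)pent-4-enoic acid F2. Its diastereomeric purity is raised by crystallising the (R)-1-phenylethylammonium salt. LiAlH4 gives the corresponding pent-4-en-1-ol F3, and Dess–Martin periodinane gives 9.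

Step 7 (Barbier allylation between two hindered carbons). Attack through the CH2 terminus, or a poor ratio, is possible with a fluxional allylindium. The fallback sets out from 12 (with 9) and comes back at 13. Borylation with Pd2(dba)3 and B2pin2 turns 12 into the configurationally stable tert-butyl (E)-3-[(4S)-2,2-dimethyl-1,3-dioxolan-4-yl]-2-[(4,4,5,5-tetramethyl-1,3,2-dioxaborolan-2-yl)methyl]acrylate F4. Heating F4 with 9 in toluene adds it through the same closed chair, now with fixed alkene geometry, and aqueous work-up of the borate gives 13.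

**Further compounds**
F1 | step 10 | tert-butyl 6-angeloyloxyelema-1,3,8,11(13)-tetraen-12-oate (C5, C6, C7, C10 arranged as in 17) | C=C[C@]1(C)C=C[C@@H](C(=C)C(=O)OC(C)(C)C)[C@@H](OC(=O)/C(C)=C\C)[C@H]1C(C)=C
F2 | step 4 | (2S,3S)-3-{(S)-[(4R)-2,2-dimethyl-1,3-dioxolan-4-yl](triethylsilyloxy)methyl}-3-methyl-2-(prop-1-en-2-yl)pent-4-enoic acid | OC(=O)[C@@H](C(C)=C)[C@](C)(C=C)[C@H](O[Si](CC)(CC)CC)[C@H]1COC(C)(C)O1
F3 | step 4 | (2S,3S)-3-{(S)-[(4R)-2,2-dimethyl-1,3-dioxolan-4-yl](triethylsilyloxy)methyl}-3-methyl-2-(prop-1-en-2-yl)pent-4-en-1-ol | OC[C@@H](C(C)=C)[C@](C)(C=C)[C@H](O[Si](CC)(CC)CC)[C@H]1COC(C)(C)O1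
F4 | step 7 | tert-butyl (E)-3-[(4S)-2,2-dimethyl-1,3-dioxolan-4-yl]-2-[(4,4,5,5-tetramethyl-1,3,2-dioxaborolan-2-yl)methyl]acrylate | CC(C)(C)OC(=O)/C(CB1OC(C)(C)C(C)(C)O1)=C/[C@H]2COC(C)(C)O2
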